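Readings and results come from a simulation with made-up constants; the scatter is artificial.

If one figure must say how soon a flask finishes, take [starting material] present over the rate at that moment.

| setting | dusk | spring | noon | dawn |
|---|---|---|---|---|
| starting material | 1.00 M | 1.00 M | 0.500 M | 0.150 M |
| free catalyst | 0.00200 M | 0.00100 M | 0.00200 M | 0.00200 M |
| time |  |  |  | 20 h |

| run | time / h | [target] / M |
|---|---|---|
| dusk run | 2.9 | 0.102 |
| dusk run | 5.7 | 0.173 |
| dusk run | 8.6 | 0.257 |
| dusk run | 11 | 0.325 |
| dusk run | 14 | 0.401 |
| dusk run | 17 | 0.475 |
| dusk run | 20 | 0.535 |
| spring run | 2.9 | 0.032 |
| spring run | 5.7 | 0.052 |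
| spring run | 8.6 | 0.056 |
| spring run | 11 | 0.089 |
| spring run | 14 | 0.103 |
| spring run | 17 | 0.108 |
| spring run | 20 | 0.126 |
| noon run | 2.9 | 0.100 |
| noon run | 5.7 | 0.167 |
| noon run | 8.6 | 0.267 |
| noon run | 11 | 0.301 |
| noon run | 14 | 0.363 |
| noon run | 17 | 0.409 |
| noon run | 20 | 0.435 |

(scatter of a reading: 0.008 M)

* apparent order in [starting material] of the starting rate, round the charge of the dusk run (the rate where two percent of its starting material have turned into target) (one fixed amount of target, the same in the runs compared)
* apparent order in [free catalyst] of the starting rate, round the charge of the dusk run (the rate where two percent of its starting material have turned into target)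
* target in the dawn run at 20 h, as a share of the starting material charged
* which of these the readings show (nothing beyond the main steps / the product kills the catalyst / the catalyst wakes slowly / the product ties up the catalyst / the substrate kills the catalyst)

- Overall: starting material -> target, with free catalyst as catalyst.
- Constant volume, constant temperature.
- The analysis sees a species whether free or bound.
- An order is taken over about fifteen percent of the charge, up and down.

1. Start with the main step at constant pace. Read the pace at 8.6 h in the dusk run, 0.0299 M h⁻¹; the noon run reads 0.0310 M h⁻¹ on half the charge. Carry that pace to the dawn run: its charge lasts 5.02 h, the emptying time. This is shorter than 20 h, so this step gives 100%.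

2. Add the slowing at low [starting material]. Between 14 h and 20 h the noon run makes 0.0120 M h⁻¹ with 0.101 M left, an emptying time of 8.42 h. Treat the dawn run as constant pace for 1.64 h, then as a pseudo-first-order tail with that time. The share drops to 92.4%.

3. Add catalyst loss. The spring run's pace falls from 0.00912 M h⁻¹ to 0.00411 M h⁻¹, with target at 0.126 M by the end. Its early emptying time is 110 h. Read this as loss under starting material: the pace halves per 660 M·min of [starting material] times hours. The noon tail had taken 307 M·min, so fresh catalyst shortens its emptying time to 6.10 h. The dawn tail takes about 54.9 M·min, less than that halving amount, so leave its own loss out. My share: 96.7%.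

4. The forecast gives 0.1 and 1.7 for the orders, 97% for the dawn run, and the substrate kills the catalyst, on this ground: “The loss therefore follows time under high substrate”.

5. The flask gives −0.21 and 2.0, 97.3%, and the substrate kills the catalyst.

    free catalyst + starting material ⇌ catalyst-substrate complex, settled at all times (1.520 M⁻¹)
    catalyst-substrate complex + free catalyst → target + 2 free catalyst (35100 M⁻¹ h⁻¹)
    free catalyst + starting material → spent catalyst + starting material (0.03744 M⁻¹ h⁻¹)

In the dawn run the main step ran through the catalyst-substrate complex for 20 h, which is 3.98 times the emptying time of 5.02 h reckoned with the pace of the dusk run, and the passing of free catalyst into spent catalyst made no difference to the 97.3% of the charge standing as target at 20 h. In the spring run free catalyst passed into spent catalyst while the main step ran; its early emptying time of 110 h promised a quarter of the charge as target at 27.5 h, but that amount stood at 61.6 h.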